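**Retrosynthetic overview**
- Target ⇒ its tris-TIPS ether; the silyl groups are removed with buffered fluoride in the same flask as the key step.
- Key disconnection C3–C4: the formyl carbon of an A-ring aldehyde acts as an acyl anion (carbene-bound Breslow intermediate) and adds to the B-ring aryl ketone carbon, two carbons that are both normally electrophilic; a chiral triazolylidene sets the C3 carbinol centre.
- O1–C2 ether ⇒ 7-O-TIPS salicylaldehyde + bis-TIPS α-chloro ketone (Williamson).
- A-ring aldehyde ⇒ 2,4-dihydroxybenzaldehyde + two prenyl bromide (double C-prenylation, then 4-O-silylation); B-ring piece ⇒ bought 2-chloro-1-(2,4-dihydroxyphenyl)ethanone.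
- Ring order: A and B rings are bought as arenes; the pyranone C ring is the only ring formed, last, in the stereo-defining step.

Assumption: the α-chloro ketone of step 3 is a catalogue compound; the hand of the triazolium salt in step 5 is chosen by analogy with 3-hydroxychroman-4-one precedent and must be confirmed on the first run (the mirror-image salt is also sold).

**Step 1**
Reactants: 1 2,4-dihydroxybenzaldehyde; 2 prenyl bromide (1-bromo-3-methylbut-2-ene, 2.3 equiv)
Product: 3 2,4-dihydroxy-3,5-bis(3-methylbut-2-en-1-yl)benzaldehyde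
Conditions: KOH (3 equiv), H2O, 0 °C → rt, 16 h
Reagents that add atoms: none
Why: Phenoxide C-alkylation in water, where the hydrated resorcinolate reacts at carbon, puts a prenyl group on C3 and C5, the only ring positions ortho/para to both oxygens; the yield is modest (about 15–25 %) because mono-prenyl and O-prenyl products also form and are separated by chromatography.

**Step 2**
Reactants: 3 2,4-dihydroxy-3,5-bis(3-methylbut-2-en-1-yl)benzaldehyde
Product: 4 2-hydroxy-3,5-bis(3-methylbut-2-en-1-yl)-4-[(triisopropylsilyl)oxy]benzaldehyde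
Conditions: TIPSCl (1.1 equiv), imidazole (2.2 equiv), DMF, 0 °C → rt
Reagents that add atoms: triisopropylsilyl chloride, CC(C)[Si](Cl)(C(C)C)C(C)C
Why: Chemoselective silyl ether formation, because the 2-OH is locked in a hydrogen bond to the formyl group while the more acidic, free 4-OH takes the single equivalent of silyl chloride.

**Step 3**
Reactants: 5 2-chloro-1-(2,4-dihydroxyphenyl)ethan-1-one
Product: 6 2-chloro-1-{2,4-bis[(triisopropylsilyl)oxy]phenyl}ethan-1-one
Conditions: TIPSOTf (2.2 equiv), 2,6-lutidine (3 equiv), CH2Cl2, −78 → 0 °C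
Reagents that add atoms: triisopropylsilyl trifluoromethanesulfonate, CC(C)[Si](OS(=O)(=O)C(F)(F)F)(C(C)C)C(C)C
Why: Silyl ether formation with a silyl triflate and a hindered, non-nucleophilic base protects both phenols, including the chelated 2-OH, without base-induced closure of the 2-hydroxy α-chloro ketone to a coumaranone or N-alkylation of the base.

**Step 4**
Reactants: 4 2-hydroxy-3,5-bis(3-methylbut-2-en-1-yl)-4-[(triisopropylsilyl)oxy]benzaldehyde; 6 2-chloro-1-{2,4-bis[(triisopropylsilyl)oxy]phenyl}ethan-1-one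
Product: 7 2-(2-{2,4-bis[(triisopropylsilyl)oxy]phenyl}-2-oxoethoxy)-3,5-bis(3-methylbut-2-en-1-yl)-4-[(triisopropylsilyl)oxy]benzaldehyde
Conditions: Cs2CO3 (1.2 equiv), MeCN, rt
Reagents that add atoms: none
Why: Williamson ether synthesis (SN2 of the salicylaldehyde phenoxide on the activated phenacyl chloride), in which TIPS ethers resist anhydrous carbonate and room temperature avoids the Rap–Stoermer aldol closure to a 2-aroylbenzofuran.

**Step 5**
Reactants: 7 2-(2-{2,4-bis[(triisopropylsilyl)oxy]phenyl}-2-oxoethoxy)-3,5-bis(3-methylbut-2-en-1-yl)-4-[(triisopropylsilyl)oxy]benzaldehyde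
Product: 10 (3R)-3-(2,4-dihydroxyphenyl)-3,7-dihydroxy-6,8-bis(3-methylbut-2-en-1-yl)chroman-4-one, via Breslow intermediate 8 (not isolated), via tris-TIPS ketol 9 (not isolated)
Conditions: (5aR,10bS)-2-(pentafluorophenyl)-5a,10b-dihydro-4H,6H-indeno[2,1-b][1,2,4]triazolo[4,3-d][1,4]oxazin-2-ium tetrafluoroborate (15 mol%), Et3N (15 mol%), toluene, Ar, rt; then AcOH (3.5 equiv), TBAF (3.3 equiv), THF, 0 °C → rt
Reagents that add atoms: none
Why: Enantioselective intramolecular crossed aldehyde–ketone benzoin reaction under chiral N-heterocyclic carbene catalysis, in which the carbene turns the formyl carbon into an acyl anion equivalent (8) that adds 6-exo to the aryl ketone with one ketone face shielded by the indane of the catalyst, setting C3 as R, after which acetic-acid-buffered fluoride cleaves the three aryl silyl ethers (and erases any O-to-O silyl drift) without acid that would dehydrate the tertiary ketol or cyclise the prenyl groups.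

**Compound list**
1 | 2,4-dihydroxybenzaldehyde | O=Cc1ccc(O)cc1O | starting material
2 | prenyl bromide (1-bromo-3-methylbut-2-ene) | CC(C)=CCBr | starting material
3 | 2,4-dihydroxy-3,5-bis(3-methylbut-2-en-1-yl)benzaldehyde | O=Cc1cc(CC=C(C)C)c(O)c(CC=C(C)C)c1O | intermediate
4 | 2-hydroxy-3,5-bis(3-methylbut-2-en-1-yl)-4-[(triisopropylsilyl)oxy]benzaldehyde | O=Cc1cc(CC=C(C)C)c(O[Si](C(C)C)(C(C)C)C(C)C)c(CC=C(C)C)c1O | intermediate
5 | 2-chloro-1-(2,4-dihydroxyphenyl)ethan-1-one | O=C(CCl)c1ccc(O)cc1O | starting material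
6 | 2-chloro-1-{2,4-bis[(triisopropylsilyl)oxy]phenyl}ethan-1-one | O=C(CCl)c1ccc(O[Si](C(C)C)(C(C)C)C(C)C)cc1O[Si](C(C)C)(C(C)C)C(C)C | intermediate
7 | 2-(2-{2,4-bis[(triisopropylsilyl)oxy]phenyl}-2-oxoethoxy)-3,5-bis(3-methylbut-2-en-1-yl)-4-[(triisopropylsilyl)oxy]benzaldehyde | O=Cc1cc(CC=C(C)C)c(O[Si](C(C)C)(C(C)C)C(C)C)c(CC=C(C)C)c1OCC(=O)c1ccc(O[Si](C(C)C)(C(C)C)C(C)C)cc1O[Si](C(C)C)(C(C)C)C(C)C | intermediate
8 | Breslow intermediate: enaminol formed by addition of the (5aR,10bS)-triazolylidene to the formyl carbon of 7 (enol geometry not defined) | OC(c1cc(CC=C(C)C)c(O[Si](C(C)C)(C(C)C)C(C)C)c(CC=C(C)C)c1OCC(=O)c1ccc(O[Si](C(C)C)(C(C)C)C(C)C)cc1O[Si](C(C)C)(C(C)C)C(C)C)=C1N(c2c(F)c(F)c(F)c(F)c2F)N=C2CO[C@@H]3Cc4ccccc4[C@@H]3N12 | intermediate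
9 | (3R)-3-{2,4-bis[(triisopropylsilyl)oxy]phenyl}-3-hydroxy-6,8-bis(3-methylbut-2-en-1-yl)-7-[(triisopropylsilyl)oxy]chroman-4-one | CC(C)=CCc1cc2c(c(CC=C(C)C)c1O[Si](C(C)C)(C(C)C)C(C)C)OC[C@](O)(c1ccc(O[Si](C(C)C)(C(C)C)C(C)C)cc1O[Si](C(C)C)(C(C)C)C(C)C)C2=O | intermediate
10 | (3R)-3-(2,4-dihydroxyphenyl)-3,7-dihydroxy-6,8-bis(3-methylbut-2-en-1-yl)chroman-4-one (CNP0211715.1) | CC(C)=CCc1cc2c(c(CC=C(C)C)c1O)OC[C@](O)(c1ccc(O)cc1O)C2=O | target

**Total step count:** 5
**Longest linear sequence:** 4 (steps 1, 2, 4, 5)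

**Steps most likely to fail**

Step 5. The ketone is electron-rich and flanked by an ortho-OTIPS group, so the chiral carbene may add slowly or with low ee. The fallback gives up catalyst control. It sets out from 7, which is cyclised with a small achiral carbene (3-benzyl-5-(2-hydroxyethyl)-4-methylthiazolium chloride, DBU, THF, 40 °C) to the racemic tris-TIPS ketol F4. Preparative chiral SFC separates F4 into 9 and the (S)-tris-TIPS ketol F5. F5 is returned to the racemate by the same carbene through retro-benzoin and recycled. The fallback comes back to the route at 9, now isolated, which is desilylated as in step 5.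

Step 1. Double C-prenylation of the free resorcinol aldehyde is low-yielding and gives mono-, O- and over-alkylated products. The fallback replaces phenoxide alkylation by halogenation and cross-coupling. It sets out from 1, which is brominated at both activated positions (Br2, NaOAc, AcOH, rt) to 3,5-dibromo-2,4-dihydroxybenzaldehyde F1. A double Suzuki–Miyaura coupling with 3-methylbut-2-en-1-ylboronic acid pinacol ester (Pd(OAc)2, bulky biarylphosphine chosen for the linear allyl product, K3PO4, THF–H2O, 40 °C) comes back to the route at 3.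

Step 4. The phenol is chelated and hindered, and base can cause silyl transfer or aldol closure to a benzofuran. The fallback forms the same ether under neutral redox-condensation conditions. It sets out from 6, whose chloride is exchanged for formate (HCO2Cs, MeOH, 60 °C) to give 2-{2,4-bis[(triisopropylsilyl)oxy]phenyl}-2-oxoethyl formate F2. F2 is methanolysed in the same flask to 2-hydroxy-1-{2,4-bis[(triisopropylsilyl)oxy]phenyl}ethan-1-one F3. Mitsunobu etherification of F3 with phenol 4 (PPh3, DIAD, THF, 0 °C) comes back to the route at 7.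

**Further compounds**
F1 | step 1 | 3,5-dibromo-2,4-dihydroxybenzaldehyde | O=Cc1cc(Br)c(O)c(Br)c1O
F2 | step 4 | 2-{2,4-bis[(triisopropylsilyl)oxy]phenyl}-2-oxoethyl formate | O=COCC(=O)c1ccc(O[Si](C(C)C)(C(C)C)C(C)C)cc1O[Si](C(C)C)(C(C)C)C(C)C
F3 | step 4 | 2-hydroxy-1-{2,4-bis[(triisopropylsilyl)oxy]phenyl}ethan-1-one | O=C(CO)c1ccc(O[Si](C(C)C)(C(C)C)C(C)C)cc1O[Si](C(C)C)(C(C)C)C(C)C
F4 | step 5 | racemic 3-{2,4-bis[(triisopropylsilyl)oxy]phenyl}-3-hydroxy-6,8-bis(3-methylbut-2-en-1-yl)-7-[(triisopropylsilyl)oxy]chroman-4-one | CC(C)=CCc1cc2c(c(CC=C(C)C)c1O[Si](C(C)C)(C(C)C)C(C)C)OCC(O)(c1ccc(O[Si](C(C)C)(C(C)C)C(C)C)cc1O[Si](C(C)C)(C(C)C)C(C)C)C2=O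
F5 | step 5 | (3S)-3-{2,4-bis[(triisopropylsilyl)oxy]phenyl}-3-hydroxy-6,8-bis(3-methylbut-2-en-1-yl)-7-[(triisopropylsilyl)oxy]chroman-4-one | CC(C)=CCc1cc2c(c(CC=C(C)C)c1O[Si](C(C)C)(C(C)C)C(C)C)OC[C@@](O)(c1ccc(O[Si](C(C)C)(C(C)C)C(C)C)cc1O[Si](C(C)C)(C(C)C)C(C)C)C2=O
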